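| setting | zeta | delta | grey | red | violet | teal |
|---|---|---|---|---|---|---|
| substrate | 0.48 M | 0.89 M | 0.50 M | 1.0 M | 0.30 M | 0.25 M |
| coupling partner | 0.95 equiv | 0.95 equiv | 0.950 equiv | 0.950 equiv | 0.950 equiv | 0.950 equiv |
| free catalyst | 0.079 mol% | 0.079 mol% | 0.079 mol% | 0.079 mol% | 0.079 mol% | 0.079 mol% |
| impurity | 55 µM | 55 µM | 55 µM | 55 µM | 55 µM | 55 µM |
| remark | run made earlier | run made earlier |  |  |  |  |
| time |  |  | 20 min | 20 min | 20 min | 20 min |

| run | time / min | target / % | substrate / % |
|---|---|---|---|
| zeta | 0.833 | 3.2 | 97.7 |
| zeta | 2.50 | 8.0 | 92.7 |
| zeta | 5.00 | 14.1 | 85.5 |
| zeta | 8.00 | 20.6 | 79.4 |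
| zeta | 10.0 | 24.8 | 74.0 |
| delta | 0.833 | 4.8 | 96.8 |
| delta | 2.50 | 10.4 | 90.0 |
| delta | 5.00 | 20.1 | 80.0 |
| delta | 8.00 | 30.8 | 69.6 |
| delta | 10.0 | 37.4 | 63.0 |

(scatter of a reading: 0.5 percentage points)

- all flasks from highest to lowest amount of target, in percent of the substrate charged, at 20 min (grey / red / violet / teal)
- the amount of target, in percent of the substrate charged of the flask you put first, at 20 min
- the amount of target, in percent of the substrate charged of the flask you put last, at 20 min

At 0.950 equiv per substrate, the coupling partner is charged in a smaller amount than the substrate, which makes it the limiting reagent in grey, red, violet and teal alike. Its ledger is therefore kept here in fractions of the substrate charge. The books open at 95.0%: the charged coupling partner over the charged substrate, the partner ceiling.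

The first entry is the target, taken in this reckoning at one coupling partner each. The delta run supports a one-to-one fate for the substrate, because at 10.0 min target and substrate add up to 100%, within the scatter of 0.5 percentage points. Delta's target of 37.4% therefore leaves 57.6% of the substrate charge on the partner's account. That balance is unread, so it may be unused coupling partner or a loss that the readings do not show.

The ceiling is the same in the four new flasks, so it gives no ranking among them. At 10.0 min the more concentrated delta run holds more target than the zeta run. This reckoning therefore commits to the order of concentration, with each flask's target under 95.0%.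

The forecast gives red > grey > violet > teal, with 66% (59% to 74%) for the first flask and 28% (22% to 33%) for the last. Its ground: “The order must follow concentration: red, grey, violet, teal.”

The flasks come out as red > grey > violet > teal. Red stands at 61.6%, inside the forecast's range for the first flask, and teal at 20.6%, under the low end of 22% of its range for the last flask.

    coupling partner + free catalyst ⇌ catalyst intermediate A (K = 2.40 /M, k = 2400 /M/min)
    substrate + catalyst intermediate A → catalyst intermediate B (k = 440 /M/min)
    catalyst intermediate B → free catalyst + target (k = 77.0 /min)
    free catalyst + impurity → spent catalyst (k = 57000 /M/min)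
    coupling partner → decomposed reagent (k = 0.0340 /min)

At 20 min, red's books close on its ceiling of 95.0% with target 61.6%, decomposed reagent 27.1% and free coupling partner 6.24%, so the partner's turnover to target stands at 2.27 times its turnover to decomposed reagent. The neighbouring flask, like red but with 0.380 equiv of coupling partner, opens its books at 38.0% and at 20.0 min holds target 31.5% and decomposed reagent 6.41% of the substrate charge.

(The runs stem from a simulated flask on assumed constants, noise included.)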